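**Plan**

1. Rings: A/C = the hydroxychromanone, B = the methoxy arene, D = the dimethylpyran. Chromene locants (O1, C2, C3, C4, C4a, C5–C8, C8a) are used for rings B/D.
2. Retrosynthetic cuts, in order: the O–Si bond of a silyl ether; the ring C ketone back to a cis carbinol; the bond from C3 of ring C to C6 of ring B (ketone arylation); the O1–C8a bond of ring D; the C4–C4a bond (Heck); the C4a–I bond.
3. Forward: ring B is bought as an anisole whose three halogens are used in order of reactivity, I (C4a, Heck), then Br (C8a, closure of ring D), then Cl (C6, union). Rings A/C come ready-made from 7-hydroxychroman-4-one and are joined to rings B/D in step 5.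
4. Enabling feature: O1 sits on C8a, ortho to C4a, and C4a carries the styrenyl C3=C4 bond that ends in the hydrogen-free carbinol carbon C2. The conjugated C3=C4 bond accepts triplet energy, so visible light can pump the easily made E side chain to Z, the only geometry in which the C2 oxygen reaches C8a–Br. A nickel alkoxide at C2 cannot undergo beta-hydride elimination.
5. Stereochemistry: the only stereocentre, C3 of ring C, is formed racemic and then set by catalyst-controlled dynamic kinetic resolution in the RuCl[(S,S)-TsDPEN](p-cymene) transfer hydrogenation (cis 3S,4S carbinol). It is carried through a buffered oxidation and a buffered desilylation.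

Key step: step 3

Assumption: compounds 1, 3 and 7 are commercial, and the (S,S)-configured catalyst is taken to give the (4S) carbinol as it does with simple aryl ketones (the mirror-image catalyst would be used if the sense proved opposite).

**Route**

Step 1
Reactants: 1 4-bromo-1-chloro-2-methoxybenzene
Product: 2 1-bromo-4-chloro-2-iodo-5-methoxybenzene
Conditions: NIS, CF3CO2H/CH2Cl2, 0 °C to rt
Reagents that add atoms: N-iodosuccinimide, O=C1CCC(=O)N1I
Why: Electrophilic aromatic iodination should go para to the methoxy group, the only strongly activated open site (the free ortho site lies between OMe and Br), so iodine enters at the carbon that becomes C4a.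

Step 2
Reactants: 2 1-bromo-4-chloro-2-iodo-5-methoxybenzene; 3 2-methylbut-3-en-2-ol
Product: 4 (E)-4-(2-bromo-5-chloro-4-methoxyphenyl)-2-methylbut-3-en-2-ol
Conditions: Pd(OAc)2 (3 mol%), Bu4NCl, NaHCO3, DMF, 55 °C
Reagents that add atoms: none
Why: Mizoroki–Heck reaction in which zerovalent palladium inserts into C–I much faster than into C–Br or C–Cl under ligand-free conditions, and syn-insertion followed by beta-hydride elimination toward the arene (the carbinol carbon has no hydrogen) should give the conjugated E-alkene, the hydrogencarbonate base sparing the ionizable tertiary allylic alcohol.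

Step 3
Reactants: 4 (E)-4-(2-bromo-5-chloro-4-methoxyphenyl)-2-methylbut-3-en-2-ol
Product: 6 aryl chloride 6-chloro-7-methoxy-2,2-dimethyl-2H-chromene, via Z-alkenol 5 (not isolated)
Conditions: [Ir(dF(CF3)ppy)2(dtbbpy)]PF6 (2 mol%), MeCN, 450 nm LEDs, rt; then NiCl2(dme) (10 mol%), dtbbpy (10 mol%), quinuclidine (10 mol%), K2CO3, 450 nm, rt, N2
Reagents that add atoms: none
Why: Proposed new method: photoexcited [Ir(dF(CF3)ppy)2(dtbbpy)]PF6 passes triplet energy to the styrenyl C3=C4 bond of 4, and the twisted triplet relaxes to Z-alkenol 5, which builds up because allylic strain between the CMe2OH group and the ortho bromine twists its alkene out of conjugation and makes it the poorer energy acceptor; zerovalent nickel (from NiCl2(dme)/dtbbpy) then inserts into the C8a–Br bond, the tertiary alkoxide that the Z-alkene holds over C8a binds nickel, and one-electron oxidation of this divalent aryl nickel alkoxide to the trivalent state by the same photocatalyst triggers C(sp2)–O reductive elimination, forming O1–C8a. The closest known reaction types are the iridium/nickel photoredox etherification of aryl bromides with alcohols and the energy-transfer E-to-Z isomerization of styrenes, already joined in one-pot isomerization/cyclization cascades that turn E-cinnamic acids into coumarins; the untested element is an intramolecular tertiary alkoxide, which chelation should favour and which cannot undergo beta-hydride elimination because C2 bears no hydrogen. Ring D closes in a 6-exo sense at the ipso carbon C8a, by contraction of a seven-membered oxanickelacycle. No stereocentre is formed. The step needs geometric gating (only 5 can reach C8a, so continuous isomerization funnels all of 4 into 6), chemoselectivity for C–Br over the electron-rich C6–Cl bond (slow to add to zerovalent nickel at room temperature) and a single site of closure, which the lone ortho bromine secures.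

Step 4
Reactants: 7 7-hydroxychroman-4-one
Product: 8 7-(triisopropylsilyloxy)chroman-4-one
Conditions: TIPSCl, imidazole, DMF, rt
Reagents that add atoms: triisopropylsilyl chloride, CC(C)[Si](Cl)(C(C)C)C(C)C
Why: Standard silylation of a phenol; the hindered silyl ether should withstand the alkoxide base, formate reduction and periodinane oxidation to come and can be removed at the end by buffered fluoride.

Step 5
Reactants: 6 6-chloro-7-methoxy-2,2-dimethyl-2H-chromene; 8 7-(triisopropylsilyloxy)chroman-4-one
Product: 9 racemic 3-(7-methoxy-2,2-dimethyl-2H-chromen-6-yl)-7-(triisopropylsilyloxy)chroman-4-one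
Conditions: Pd2(dba)3 (2.5 mol%), XPhos (6 mol%), NaOtBu, toluene, 70 °C
Reagents that add atoms: none
Why: Palladium-catalysed alpha-arylation of a ketone enolate (Buchwald–Hartwig–Miura type) with a bulky dialkylbiarylphosphine that activates the electron-rich ortho-methoxy aryl chloride; the hindered aryl group should stop the reaction at monoarylation, C3 of ring C is formed racemic on purpose, and any isoflavone formed by over-oxidation is reduced to the same carbinol in step 6.

Step 6
Reactants: 9 racemic 3-(7-methoxy-2,2-dimethyl-2H-chromen-6-yl)-7-(triisopropylsilyloxy)chroman-4-one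
Product: 10 (3S,4S)-3-(7-methoxy-2,2-dimethyl-2H-chromen-6-yl)-7-(triisopropylsilyloxy)chroman-4-ol (cis)
Conditions: RuCl[(S,S)-TsDPEN](p-cymene) (2 mol%), HCO2H/Et3N (1:1), EtOAc, 40 °C
Reagents that add atoms: none
Why: Noyori–Ikariya asymmetric transfer hydrogenation with dynamic kinetic resolution, a known way to cis-isoflavan-4-ols, in which triethylamine racemizes C3 through the enol faster than reduction, the (S,S) catalyst delivers hydride to the carbonyl face that gives the (4S) carbinol (aryl ketone model) and does so anti to the 3-aryl group, so the (3S) ketone is the one consumed and the cis (3S,4S) alcohol should result, while the unpolarized chromene C3=C4 bond is not reduced.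

Step 7
Reactants: 10 (3S,4S)-3-(7-methoxy-2,2-dimethyl-2H-chromen-6-yl)-7-(triisopropylsilyloxy)chroman-4-ol
Product: 11 (3S)-3-(7-methoxy-2,2-dimethyl-2H-chromen-6-yl)-7-(triisopropylsilyloxy)chroman-4-one
Conditions: Dess–Martin periodinane, NaHCO3, CH2Cl2, 0 °C
Reagents that add atoms: none
Why: Dess–Martin oxidation of the benzylic carbinol under hydrogencarbonate buffering is non-basic and only weakly acidic, so the ketone should return without enolization and C3 keeps its S configuration.

Step 8
Reactants: 11 (3S)-3-(7-methoxy-2,2-dimethyl-2H-chromen-6-yl)-7-(triisopropylsilyloxy)chroman-4-one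
Product: 12 (3S)-7-hydroxy-3-(7-methoxy-2,2-dimethyl-2H-chromen-6-yl)chroman-4-one
Conditions: Bu4NF/AcOH (1:1), THF, 0 °C
Reagents that add atoms: none
Why: Fluoride cleaves the aryl silyl ether (the para-acyl phenoxide is a good leaving group), and acetic acid buffering keeps the medium too weakly basic to enolize the alpha-aryl ketone and too weakly acidic to protonate the electron-rich chromene, so the (3S) target should be released unchanged.

**Compound list**

1 | 4-bromo-1-chloro-2-methoxybenzene | COc1cc(Br)ccc1Cl | starting material
2 | 1-bromo-4-chloro-2-iodo-5-methoxybenzene | COc1cc(Br)c(I)cc1Cl | intermediate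
3 | 2-methylbut-3-en-2-ol | C=CC(C)(C)O | starting material
4 | (E)-4-(2-bromo-5-chloro-4-methoxyphenyl)-2-methylbut-3-en-2-ol | COc1cc(Br)c(/C=C/C(C)(C)O)cc1Cl | intermediate
5 | (Z)-4-(2-bromo-5-chloro-4-methoxyphenyl)-2-methylbut-3-en-2-ol | COc1cc(Br)c(/C=C\C(C)(C)O)cc1Cl | intermediate
6 | 6-chloro-7-methoxy-2,2-dimethyl-2H-chromene | COc1cc2OC(C)(C)C=Cc2cc1Cl | intermediate
7 | 7-hydroxychroman-4-one | O=C1CCOc2cc(O)ccc12 | starting material
8 | 7-(triisopropylsilyloxy)chroman-4-one | O=C1CCOc2cc(O[Si](C(C)C)(C(C)C)C(C)C)ccc12 | intermediate
9 | racemic 3-(7-methoxy-2,2-dimethyl-2H-chromen-6-yl)-7-(triisopropylsilyloxy)chroman-4-one | COc1cc2OC(C)(C)C=Cc2cc1C1COc2cc(O[Si](C(C)C)(C(C)C)C(C)C)ccc2C1=O | intermediate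
10 | (3S,4S)-3-(7-methoxy-2,2-dimethyl-2H-chromen-6-yl)-7-(triisopropylsilyloxy)chroman-4-ol | COc1cc2OC(C)(C)C=Cc2cc1[C@H]1COc2cc(O[Si](C(C)C)(C(C)C)C(C)C)ccc2[C@H]1O | intermediate
11 | (3S)-3-(7-methoxy-2,2-dimethyl-2H-chromen-6-yl)-7-(triisopropylsilyloxy)chroman-4-one | COc1cc2OC(C)(C)C=Cc2cc1[C@H]1COc2cc(O[Si](C(C)C)(C(C)C)C(C)C)ccc2C1=O | intermediate
12 | (3S)-7-hydroxy-3-(7-methoxy-2,2-dimethyl-2H-chromen-6-yl)chroman-4-one | COc1cc2c(cc1[C@H]1COc3cc(O)ccc3C1=O)C=CC(C)(C)O2 | target

**Step count**

Total steps: 8. Longest linear sequence: 7 (steps 1, 2, 3, 5, 6, 7, 8).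

**Steps most likely to fail**

Step 3 (Proposed new method). The aryl nickel species formed from 4 may be reduced at C8a before the side chain has turned to Z, the hindered tertiary alkoxide may be slow to eliminate from nickel, or the product may be sensitized and ring-open. Fallback: geometry and C–O bond are made in separate known operations. From 2, Sonogashira coupling at the iodide with 2-methylbut-3-yn-2-ol (PdCl2(PPh3)2, CuI, Et3N, rt) gives 4-(2-bromo-5-chloro-4-methoxyphenyl)-2-methylbut-3-yn-2-ol F1. Semihydrogenation over Pd on CaCO3 poisoned with Pb(OAc)2, with quinoline, gives Z-alkenol 5 as an isolated compound. Thermal Buchwald–Hartwig-type intramolecular etherification (Pd(OAc)2, 2-(di-tert-butylphosphino)-1,1'-binaphthyl, Cs2CO3, toluene, 80 °C) then closes the same O1–C8a bond and comes back to the route at 6.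

Step 5. Oxidative addition of the electron-rich, ortho-substituted aryl chloride may be slow, leaving the chromanone enolate time to open by beta-elimination of the aryloxide or to lose its silyl group to alkoxide. Fallback: the aryl–C3 bond is made at the sp2 level. From 6, Miyaura borylation (Pd2(dba)3, XPhos, bis(pinacolato)diboron, KOAc, dioxane, 100 °C) gives 2-(7-methoxy-2,2-dimethyl-2H-chromen-6-yl)-4,4,5,5-tetramethyl-1,3,2-dioxaborolane F2. Separately, commercial 1-(2,4-dihydroxyphenyl)ethanone is silylated at the non-chelated hydroxyl to 1-[2-hydroxy-4-(triisopropylsilyloxy)phenyl]ethanone F3, condensed with N,N-dimethylformamide dimethyl acetal to (E)-3-(dimethylamino)-1-[2-hydroxy-4-(triisopropylsilyloxy)phenyl]prop-2-en-1-one F4, and cyclized with iodine to 3-iodo-7-(triisopropylsilyloxy)-4H-chromen-4-one F5. Suzuki–Miyaura coupling of F2 with F5 (PdCl2(dppf), K3PO4, dioxane, 60 °C) gives the isoflavone 3-(7-methoxy-2,2-dimethyl-2H-chromen-6-yl)-7-(triisopropylsilyloxy)-4H-chromen-4-one F6. The transfer hydrogenation of step 6, with the same catalyst, should reduce first the enone C=C bond and then, with dynamic kinetic resolution, the carbonyl, coming back to the route at 10.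

Step 6. Racemization of the hindered ortho-methoxy ketone may not keep pace with reduction, which would erode diastereo- and enantiocontrol, and the formate medium may slowly protonate the electron-rich chromene. Fallback: resolution instead of asymmetric catalysis. From 9, buffered desilylation as in step 8 gives racemic 7-hydroxy-3-(7-methoxy-2,2-dimethyl-2H-chromen-6-yl)chroman-4-one F7. Preparative chromatography on a chiral stationary phase separates 12 from (3R)-7-hydroxy-3-(7-methoxy-2,2-dimethyl-2H-chromen-6-yl)chroman-4-one F8, which is racemized with triethylamine back to F7 and recycled. The route is rejoined at 12.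

**Further compounds**

F1 | step 3 | 4-(2-bromo-5-chloro-4-methoxyphenyl)-2-methylbut-3-yn-2-ol | COc1cc(Br)c(C#CC(C)(C)O)cc1Cl
F2 | step 5 | 2-(7-methoxy-2,2-dimethyl-2H-chromen-6-yl)-4,4,5,5-tetramethyl-1,3,2-dioxaborolane | COc1cc2OC(C)(C)C=Cc2cc1B1OC(C)(C)C(C)(C)O1
F3 | step 5 | 1-[2-hydroxy-4-(triisopropylsilyloxy)phenyl]ethanone | CC(=O)c1ccc(O[Si](C(C)C)(C(C)C)C(C)C)cc1O
F4 | step 5 | (E)-3-(dimethylamino)-1-[2-hydroxy-4-(triisopropylsilyloxy)phenyl]prop-2-en-1-one | CN(C)/C=C/C(=O)c1ccc(O[Si](C(C)C)(C(C)C)C(C)C)cc1O
F5 | step 5 | 3-iodo-7-(triisopropylsilyloxy)-4H-chromen-4-one | O=c1c(I)coc2cc(O[Si](C(C)C)(C(C)C)C(C)C)ccc12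
F6 | step 5 | 3-(7-methoxy-2,2-dimethyl-2H-chromen-6-yl)-7-(triisopropylsilyloxy)-4H-chromen-4-one | COc1cc2OC(C)(C)C=Cc2cc1-c1coc2cc(O[Si](C(C)C)(C(C)C)C(C)C)ccc2c1=O
F7 | step 6 | racemic 7-hydroxy-3-(7-methoxy-2,2-dimethyl-2H-chromen-6-yl)chroman-4-one | COc1cc2c(cc1C1COc3cc(O)ccc3C1=O)C=CC(C)(C)O2
F8 | step 6 | (3R)-7-hydroxy-3-(7-methoxy-2,2-dimethyl-2H-chromen-6-yl)chroman-4-one | COc1cc2c(cc1[C@@H]1COc3cc(O)ccc3C1=O)C=CC(C)(C)O2
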